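The cyclohexa-2,5-diene ring (C1 bears OAc, C2 OMe, C4 OH, C6 the side chain) is disconnected across C1–C6 and C4–C5 into a terminal alkyne and a (1Z,3E)-1,2,4-trioxygenated butadiene. The key step, an intramolecular Diels–Alder reaction, forms both bonds and both ring stereocentres at once. It exploits the 1,4-relationship of the two acetoxy-bearing carbons (ring C1 and side-chain C2'): a temporary di-tert-butylsilylene bridge between their oxygens lets the (R)-carbinol of a homopropargylic alcohol steer the alkyne to one diene face through a seven-membered silaketal ring and fixes the regiochemistry, while suprafacial addition sets the C1 and C4 oxygens cis. Tether cleavage and diacetylation follow.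

Key step: step 6

Abbreviations: TBS = tert-butyldimethylsilyl, Tf = trifluoromethanesulfonyl, Ts = p-toluenesulfonyl.

Step 1
Reactants: 1 (R)-epichlorohydrin; 2 dodecylmagnesium bromide
Product: 4 (R)-2-tridecyloxirane, via (R)-1-chloropentadecan-2-ol 3 (not isolated)
Conditions: CuI (10 mol %), THF, −40 to 0 °C; then NaOH (powdered), Et2O, rt
Reagents that add atoms: none
Why: Copper-catalysed Grignard opening of the epoxide at its unsubstituted carbon, then base-induced intramolecular Williamson closure of the chlorohydrin, should carry the stereocentre of 1 unchanged into the new terminal epoxide, because no bond at that carbon is broken.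

Step 2
Reactants: 4 (R)-2-tridecyloxirane; 5 lithium acetylide–ethylenediamine complex
Product: 6 (R)-heptadec-1-yn-4-ol
Conditions: DMSO/THF, 0 °C to rt; NH4Cl (aq) work-up
Reagents that add atoms: none
Why: SN2 opening of the terminal epoxide by the acetylide at its CH2 group (epoxide alkynylation) leaves the carbinol stereocentre untouched and should give the (R)-homopropargylic alcohol.

Step 3
Reactants: 6 (R)-heptadec-1-yn-4-ol; 7 but-2-yne-1,4-diol
Product: 9 4-({di-tert-butyl[(4R)-heptadec-1-yn-4-yloxy]silyl}oxy)but-2-yn-1-ol, via silyl triflate 8 (not isolated)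
Conditions: t-Bu2Si(OTf)2 (1.05 equiv), 2,6-lutidine, CH2Cl2, −78 to 0 °C; then 7 (5 equiv), imidazole, DMF, 0 °C to rt
Reagents that add atoms: di-tert-butylsilyl bis(trifluoromethanesulfonate), CC(C)(C)[Si](OS(=O)(=O)C(F)(F)F)(OS(=O)(=O)C(F)(F)F)C(C)(C)C
Why: Sequential silylation (unsymmetrical silaketal formation): the hindered secondary alcohol should displace only one triflate of the bulky bis(triflate), and the remaining Si–OTf is then taken by one primary hydroxyl of the diol, used in excess to suppress double silylation.

Step 4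
Reactants: 9 4-({di-tert-butyl[(4R)-heptadec-1-yn-4-yloxy]silyl}oxy)but-2-yn-1-ol
Product: 11 (2E)-4-({di-tert-butyl[(4R)-heptadec-1-yn-4-yloxy]silyl}oxy)-3-methoxybut-2-enal, via ynal 10 (not isolated)
Conditions: MnO2 (activated, excess), CH2Cl2, rt; filtration through Celite; then MeOH (10 equiv), 1,4-diazabicyclo[2.2.2]octane (10 mol %), 0 °C
Reagents that add atoms: methanol, CO
Why: MnO2 oxidation of the propargylic alcohol gives the ynal, and amine-catalysed oxa-Michael addition of methanol to its β-carbon should give the β-methoxy enal, whose double-bond geometry (E drawn) is immaterial because that bond becomes a single bond in step 5.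

Step 5
Reactants: 11 (2E)-4-({di-tert-butyl[(4R)-heptadec-1-yn-4-yloxy]silyl}oxy)-3-methoxybut-2-enal
Product: 12 di-tert-butyl{[(1Z,3E)-4-(tert-butyldimethylsilyloxy)-2-methoxybuta-1,3-dien-1-yl]oxy}[(4R)-heptadec-1-yn-4-yloxy]silane
Conditions: TBSOTf (1.3 equiv), Et3N (3 equiv), Et2O, −78 to 0 °C; pentane extraction, filtration through Et3N-deactivated alumina
Reagents that add atoms: tert-butyldimethylsilyl trifluoromethanesulfonate, CC(C)(C)[Si](C)(C)OS(=O)(=O)C(F)(F)F
Why: Soft enolisation of a vinylogous ester: O-silylation of the aldehyde and γ-deprotonation by Et3N should give the dienol ether, the s-trans enal leading to the 3E enol ether and deprotonation beside the methoxy-bearing carbon placing the tether oxygen cis to OMe (1Z), as is usual for α-oxygenated ketone enol ethers, so that both terminal oxygens point outward and either enal isomer converges on one diene.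

Step 6
Reactants: 12 di-tert-butyl{[(1Z,3E)-4-(tert-butyldimethylsilyloxy)-2-methoxybuta-1,3-dien-1-yl]oxy}[(4R)-heptadec-1-yn-4-yloxy]silane
Product: 13 silylene-bridged cycloadduct: (1S,4R)-4-(tert-butyldimethylsilyloxy)-2-methoxycyclohexa-2,5-diene whose C1 oxygen and the (2R)-oxygen of its 6-(2-oxypentadecyl) chain are joined by Si(t-Bu)2 in a seven-membered 1,3-dioxa-2-silepane ring fused at C1–C6
Conditions: toluene (0.01 M), BHT (0.1 equiv), 2,6-di-tert-butylpyridine (0.2 equiv), base-washed sealed tube, 180 °C
Reagents that add atoms: none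
Why: A concerted thermal [4+2] cycloaddition (type 1 intramolecular Diels–Alder) joins the two alkyne carbons to the termini of the tethered (1Z,3E)-diene, forming C6–C1 and C5–C4 and delivering the cyclohexa-2,5-diene with its enol ether and both carbinol carbons already at the oxidation level of the target. The closest known reactions are thermal intramolecular Diels–Alder reactions of dienynes with unactivated alkynes and silicon-tethered (silaketal) Diels–Alder reactions of silyl dienol ethers. The six-membered carbocycle closes by the cycloaddition itself, and the seven-membered 1,3-dioxa-2-silepane ring closes through the same C1–C6 bond in the fused (exo) mode, the reverse orientation requiring a more strained eight-membered bridge. C1 and C4 become cis because addition is suprafacial on a diene whose two terminal oxygens are both outside, and their absolute sense follows from the (R)-carbinol, since in the chair-like seven-membered transition-state ring the tridecyl chain lies pseudo-equatorial and away from the tert-butyl groups on silicon, which places the alkyne on the diene face leading to (1S,4R). The step needs regiocontrol (C6 bonded to C1, next to the OMe-bearing C2) and facial control, both secured by the short tether, and chemoselectivity against intermolecular reaction and aromatisation, secured by high dilution, a radical inhibitor, a hindered base and the poor leaving-group ability of the two silyl ethers, whose trans relation to the 1,4-hydrogens also blocks thermal syn elimination. Only the diene isomer with the tether oxygen outside can reach the alkyne, so minor geometric isomers should not give stereoisomeric adducts.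

Step 7
Reactants: 13 silylene-bridged cycloadduct
Product: 14 (1S,4R)-4-(tert-butyldimethylsilyloxy)-6-[(2R)-2-hydroxypentadecyl]-2-methoxycyclohexa-2,5-dien-1-ol
Conditions: HF·pyridine, pyridine, THF, 0 °C; NaHCO3 (aq) quench
Reagents that add atoms: none
Why: Selective desilylation: the dialkoxysilane, with two electronegative oxygens on silicon, should be cleaved by buffered HF·pyridine at 0 °C faster than the secondary trialkylsilyl ether, as is known for di-tert-butylsilylene acetals beside TBS ethers.

Step 8
Reactants: 14 (1S,4R)-4-(tert-butyldimethylsilyloxy)-6-[(2R)-2-hydroxypentadecyl]-2-methoxycyclohexa-2,5-dien-1-ol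
Product: 15 (1S,4R)-6-[(2R)-2-acetoxypentadecyl]-4-(tert-butyldimethylsilyloxy)-2-methoxycyclohexa-2,5-dien-1-yl acetate
Conditions: Ac2O, pyridine, 4-(dimethylamino)pyridine (cat.), CH2Cl2, 0 °C to rt
Reagents that add atoms: acetic anhydride, CC(=O)OC(C)=O
Why: Amine-catalysed acetylation (nucleophilic acyl transfer) of both secondary hydroxyls takes place at oxygen without touching any stereocentre, and the mildly basic medium spares the silyl ether and the enol ether.

Step 9
Reactants: 15 (1S,4R)-6-[(2R)-2-acetoxypentadecyl]-4-(tert-butyldimethylsilyloxy)-2-methoxycyclohexa-2,5-dien-1-yl acetate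
Product: 16 (1S,4R)-6-[(2R)-2-acetoxypentadecyl]-4-hydroxy-2-methoxycyclohexa-2,5-dien-1-yl acetate (CNP0123936.1)
Conditions: HF·pyridine, pyridine, THF, 0 °C to rt; NaHCO3 (aq) quench
Reagents that add atoms: none
Why: Fluoride-mediated cleavage of the TBS ether under buffered, non-basic conditions should free the C4 hydroxyl while leaving both acetates and the methyl enol ether intact and avoiding base-induced 1,4-elimination of acetic acid.

Compound list
1 | (R)-epichlorohydrin | ClC[C@H]1CO1 | starting material
2 | dodecylmagnesium bromide | CCCCCCCCCCCC[Mg]Br | starting material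
3 | (R)-1-chloropentadecan-2-ol | CCCCCCCCCCCCC[C@H](CCl)O | intermediate (not isolated)
4 | (R)-2-tridecyloxirane | CCCCCCCCCCCCC[C@@H]1CO1 | intermediate
5 | lithium acetylide–ethylenediamine complex | [Li+].[C-]#C.NCCN | starting material
6 | (R)-heptadec-1-yn-4-ol | CCCCCCCCCCCCC[C@H](CC#C)O | intermediate
7 | but-2-yne-1,4-diol | OCC#CCO | starting material
8 | di-tert-butyl[(4R)-heptadec-1-yn-4-yloxy]silyl trifluoromethanesulfonate | CCCCCCCCCCCCC[C@H](CC#C)O[Si](C(C)(C)C)(C(C)(C)C)OS(=O)(=O)C(F)(F)F | intermediate (not isolated)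
9 | 4-({di-tert-butyl[(4R)-heptadec-1-yn-4-yloxy]silyl}oxy)but-2-yn-1-ol | CCCCCCCCCCCCC[C@H](CC#C)O[Si](C(C)(C)C)(C(C)(C)C)OCC#CCO | intermediate
10 | 4-({di-tert-butyl[(4R)-heptadec-1-yn-4-yloxy]silyl}oxy)but-2-ynal | CCCCCCCCCCCCC[C@H](CC#C)O[Si](C(C)(C)C)(C(C)(C)C)OCC#CC=O | intermediate (not isolated)
11 | (2E)-4-({di-tert-butyl[(4R)-heptadec-1-yn-4-yloxy]silyl}oxy)-3-methoxybut-2-enal | CCCCCCCCCCCCC[C@H](CC#C)O[Si](C(C)(C)C)(C(C)(C)C)OC/C(OC)=C\C=O | intermediate
12 | di-tert-butyl{[(1Z,3E)-4-(tert-butyldimethylsilyloxy)-2-methoxybuta-1,3-dien-1-yl]oxy}[(4R)-heptadec-1-yn-4-yloxy]silane | CCCCCCCCCCCCC[C@H](CC#C)O[Si](C(C)(C)C)(C(C)(C)C)O/C=C(OC)/C=C/O[Si](C)(C)C(C)(C)C | intermediate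
13 | silylene-bridged cycloadduct: (1S,4R)-4-(tert-butyldimethylsilyloxy)-2-methoxycyclohexa-2,5-diene with C1–O and the side-chain (2R)–O joined by Si(t-Bu)2 (seven-membered 1,3-dioxa-2-silepane fused at C1–C6, tridecyl on the carbinol carbon) | CCCCCCCCCCCCC[C@H](CC1=C[C@@H](O[Si](C)(C)C(C)(C)C)C=C(OC)[C@H]1O[Si]2(C(C)(C)C)C(C)(C)C)O2 | intermediate
14 | (1S,4R)-4-(tert-butyldimethylsilyloxy)-6-[(2R)-2-hydroxypentadecyl]-2-methoxycyclohexa-2,5-dien-1-ol | CCCCCCCCCCCCC[C@H](CC1=C[C@@H](O[Si](C)(C)C(C)(C)C)C=C(OC)[C@H]1O)O | intermediate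
15 | (1S,4R)-6-[(2R)-2-acetoxypentadecyl]-4-(tert-butyldimethylsilyloxy)-2-methoxycyclohexa-2,5-dien-1-yl acetate | CCCCCCCCCCCCC[C@H](CC1=C[C@@H](O[Si](C)(C)C(C)(C)C)C=C(OC)[C@H]1OC(C)=O)OC(C)=O | intermediate
16 | (1S,4R)-6-[(2R)-2-acetoxypentadecyl]-4-hydroxy-2-methoxycyclohexa-2,5-dien-1-yl acetate | CCCCCCCCCCCCC[C@H](CC1=C[C@@H](O)C=C(OC)[C@H]1OC(C)=O)OC(C)=O | target

Total step count: 9. Longest linear sequence: 9 steps (from 1).

Steps most likely to fail

Step 6. The cycloaddition of an unactivated alkyne across a seven-membered tether may be too slow, so that thermal decomposition of the dienol ether competes, and the facial bias exerted by the remote carbinol may be modest. The fallback activates the dienophile with a traceless, polarity-matched sulfone and sets out from 12. Deprotonation of the terminal alkyne (n-BuLi, THF, −78 °C) and quenching with p-toluenesulfonyl fluoride should give the alkynyl sulfone F1. The sulfone makes C6 the electrophilic alkyne carbon, which matches the nucleophilic diene terminus C1 that the tether already presents, so the intramolecular Diels–Alder reaction should run near room temperature to the 5-tosyl cycloadduct F2. Reductive desulfonylation of the vinyl sulfone (Na(Hg), Na2HPO4, MeOH/THF, −20 °C) comes back to the route at 13.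

Step 5. γ-Deprotonation may place the tether oxygen inside the diene (wrong enol ether geometry at C1), or silylation may compete at other sites, leaving little cyclisable diene. The fallback forms the tether and the diene in one operation from the other aldehyde tautomer; it sets out from 6 and comes back at 12. Horner–Wadsworth–Emmons reaction of (tert-butyldimethylsilyloxy)acetaldehyde with methyl 2-(dimethoxyphosphoryl)-2-methoxyacetate (LiN(SiMe3)2, THF) should give methyl (2Z)-4-(tert-butyldimethylsilyloxy)-2-methoxybut-2-enoate F3 (geometry immaterial). Reduction with i-Bu2AlH gives (2Z)-4-(tert-butyldimethylsilyloxy)-2-methoxybut-2-en-1-ol F4, and MnO2 oxidation gives (2Z)-4-(tert-butyldimethylsilyloxy)-2-methoxybut-2-enal F5. Alcohol 6 is converted into silyl triflate 8 as in step 3 and treated with F5 and Et3N. The tether-bearing enol ether then arises by O-silylation of the s-trans α-methoxy enal and should be outside by construction, while the distal OTBS terminus is expected anti on steric grounds, giving 12.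

Step 4. The ynal may oligomerise under amine catalysis, or methanol may add twice to give the β,β-dimethoxy acetal. The fallback carries out the oxa-Michael addition at the ester oxidation level; it sets out from 6 and comes back at 11. Silyl triflate 8 (from 6 as in step 3) is treated with methyl 4-hydroxybut-2-ynoate and imidazole to give methyl 4-({di-tert-butyl[(4R)-heptadec-1-yn-4-yloxy]silyl}oxy)but-2-ynoate F6. Phosphine-catalysed addition of methanol (PBu3, MeOH/CH2Cl2) should give methyl (2E)-4-({di-tert-butyl[(4R)-heptadec-1-yn-4-yloxy]silyl}oxy)-3-methoxybut-2-enoate F7. Reduction with i-Bu2AlH (CH2Cl2, −78 °C) gives (2E)-4-({di-tert-butyl[(4R)-heptadec-1-yn-4-yloxy]silyl}oxy)-3-methoxybut-2-en-1-ol F8, and MnO2 oxidation returns 11.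

Further compounds
F1 | step 6 | di-tert-butyl{[(1Z,3E)-4-(tert-butyldimethylsilyloxy)-2-methoxybuta-1,3-dien-1-yl]oxy}{[(4R)-1-(p-tolylsulfonyl)heptadec-1-yn-4-yl]oxy}silane | CCCCCCCCCCCCC[C@H](CC#CS(=O)(=O)c1ccc(C)cc1)O[Si](C(C)(C)C)(C(C)(C)C)O/C=C(OC)/C=C/O[Si](C)(C)C(C)(C)C
F2 | step 6 | 5-(p-tolylsulfonyl) analogue of cycloadduct 13 (same configuration at C1, C4 and the carbinol carbon) | CCCCCCCCCCCCC[C@H](CC1=C(S(=O)(=O)c3ccc(C)cc3)[C@@H](O[Si](C)(C)C(C)(C)C)C=C(OC)[C@H]1O[Si]2(C(C)(C)C)C(C)(C)C)O2
F3 | step 5 | methyl (2Z)-4-(tert-butyldimethylsilyloxy)-2-methoxybut-2-enoate | COC(=O)/C(OC)=C/CO[Si](C)(C)C(C)(C)C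
F4 | step 5 | (2Z)-4-(tert-butyldimethylsilyloxy)-2-methoxybut-2-en-1-ol | OC/C(OC)=C/CO[Si](C)(C)C(C)(C)C
F5 | step 5 | (2Z)-4-(tert-butyldimethylsilyloxy)-2-methoxybut-2-enal | O=C/C(OC)=C/CO[Si](C)(C)C(C)(C)C
F6 | step 4 | methyl 4-({di-tert-butyl[(4R)-heptadec-1-yn-4-yloxy]silyl}oxy)but-2-ynoate | CCCCCCCCCCCCC[C@H](CC#C)O[Si](C(C)(C)C)(C(C)(C)C)OCC#CC(=O)OC
F7 | step 4 | methyl (2E)-4-({di-tert-butyl[(4R)-heptadec-1-yn-4-yloxy]silyl}oxy)-3-methoxybut-2-enoate | CCCCCCCCCCCCC[C@H](CC#C)O[Si](C(C)(C)C)(C(C)(C)C)OC/C(OC)=C\C(=O)OC
F8 | step 4 | (2E)-4-({di-tert-butyl[(4R)-heptadec-1-yn-4-yloxy]silyl}oxy)-3-methoxybut-2-en-1-ol | CCCCCCCCCCCCC[C@H](CC#C)O[Si](C(C)(C)C)(C(C)(C)C)OC/C(OC)=C\CO
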